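The seven-membered ring is cut at C6–C7 and C9–C10 (daucane numbering): its C6(O)–C7–C8(Me)=C9–C10(O) segment is the retron of a double allylation. In the key step a cis-1,4-dialdehyde (C6 and C10 formyl groups on cyclopentane carbons C5 and C1) is annulated with a chiral γ-silyl methallylborane that acts as a 2-methylpropene-1,3-diyl linchpin. Allylboration at C10, then intramolecular Hosomi–Sakurai closure at C6, forms both bonds, both carbinol stereocentres and the C8=C9 alkene that later carries the epoxide. The dialdehyde comes from ozonolysis of a cyclobutene made by enone–acetylene [2+2] photocycloaddition, which fixes the cis ring fusion and quaternary C1.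

Key step: step 7

Numbering: C1 = angular C–CH3, C2 = CH–OH, C3 = CH2, C4 = C(OH)(i-Pr), C5 = ring-fusion CH, C6 = CH–OAng, C7 = CH2, C8 = C(CH3) and C9 = CH of the epoxide, C10 = CH–OAng; ring A = cyclopentane, ring B = cycloheptane; β = the face of the C1 methyl group.
Assumption: the (+)-α-pinene-derived diisopinocampheylborane adds to the si face of the C10 aldehyde, as it does with simple aldehydes; the antipodal borane would be used otherwise.

Step 1
Reactants: 1 (S)-4-(tert-butyldimethylsilyloxy)cyclopent-2-en-1-one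
Product: 2 (3S,4S)-4-(tert-butyldimethylsilyloxy)-3-methyl-1-(trimethylsilyloxy)cyclopent-1-ene
Conditions: Me2CuLi, TMSCl, THF, −78 °C
Reagents that add atoms: lithium dimethylcuprate, [Li+].C[Cu-]C; chlorotrimethylsilane, C[Si](C)(C)Cl
Why: Cuprate 1,4-addition with silyl trapping of the enolate should place the methyl group anti to the adjacent silyloxy group; this methyl-bearing stereocentre is only transient.

Step 2
Reactants: 2 (3S,4S)-4-(tert-butyldimethylsilyloxy)-3-methyl-1-(trimethylsilyloxy)cyclopent-1-ene
Product: 3 (S)-4-(tert-butyldimethylsilyloxy)-3-methylcyclopent-2-en-1-one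
Conditions: Pd(OAc)2 (1.05 equiv), MeCN, rt
Reagents that add atoms: none
Why: Saegusa–Ito oxidation (palladation of the silyl enol ether, then β-hydride elimination toward the methyl-bearing carbon) should regenerate the enone with the β-methyl group in place and leave the silyloxy stereocentre untouched.

Step 3
Reactants: 3 (S)-4-(tert-butyldimethylsilyloxy)-3-methylcyclopent-2-en-1-one
Product: 4 cis-fused 4-(tert-butyldimethylsilyloxy)-5-methylbicyclo[3.2.0]hept-6-en-2-one with the silyloxy group anti to the cyclobutene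
Conditions: HC≡CH (sat.), hν (medium-pressure Hg lamp, uranium-glass filter), acetone, −78 °C, partial conversion
Reagents that add atoms: acetylene, C#C
Why: Enone–alkyne [2+2] photocycloaddition should give the cis-fused cyclobutene, acetylene adding to the enone face anti to the neighbouring silyloxy group, which sets quaternary C1 and C5 with both future formyl carbons cis.

Step 4
Reactants: 4 cis-fused 4-(tert-butyldimethylsilyloxy)-5-methylbicyclo[3.2.0]hept-6-en-2-one
Product: 5 4-(tert-butyldimethylsilyloxy)-2-isopropyl-5-methylbicyclo[3.2.0]hept-6-en-2-ol with the hydroxyl syn to the cyclobutene (4α-OH in daucane terms)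
Conditions: i-PrMgCl, LaCl3·2LiCl (0.3 equiv), THF, 0 °C
Reagents that add atoms: isopropylmagnesium chloride, CC(C)[Mg]Cl
Why: Lanthanum-promoted Grignard 1,2-addition (suppressing enolisation and β-hydride reduction) should occur on the convex face of the bicyclo[3.2.0]heptenone, anti to the cyclobutene, giving the tertiary alcohol with isopropyl β and hydroxyl α.

Step 5
Reactants: 5 tertiary alcohol
Product: 6 triethylsilyl ether of 5
Conditions: TESOTf, 2,6-lutidine, CH2Cl2, −78 → 0 °C
Reagents that add atoms: triethylsilyl trifluoromethanesulfonate, CC[Si](CC)(CC)OS(=O)(=O)C(F)(F)F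
Why: Silyl triflate silylation of the hindered tertiary alcohol prevents lactol formation with the C10 aldehyde and protonolysis of the borane in step 7.

Step 6
Reactants: 6 bis-silylated cyclobutene
Product: 7 cis-dialdehyde: 1-methyl-5β-(tert-butyldimethylsilyloxy)-3β-isopropyl-3α-(triethylsilyloxy)cyclopentane-1α,2α-dicarbaldehyde (both formyl groups on the face of the OTES group)
Conditions: O3, pyridine (3 equiv), CH2Cl2, −78 °C; used crude
Reagents that add atoms: ozone, [O-][O+]=O
Why: Pyridine-modified ozonolysis should cleave the cyclobutene directly to the cis-1,4-dialdehyde without a reductive work-up, touching no stereocentre and avoiding base that could epimerise C5.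

Step 7
Reactants: 7 cis-dialdehyde; 8 trimethyl(2-methylallyl)silane
Product: 11 2β-TBSO-4α-TESO-daucan-8-ene-6β,10α-diol, via silylallylborane 9 (not isolated), via boryloxy allylsilane 10 (not isolated)
Conditions: 8, s-BuLi, TMEDA, THF, −78 → −30 °C; (−)-Ipc2BOMe, −78 °C; BF3·OEt2, −78 °C; then 7 (1.0 equiv), −78 °C; then BF3·OEt2 (2 equiv), −78 → −40 °C; NaOH, H2O2, 0 °C
Reagents that add atoms: none
Why: Proposed new method: borane 9 acts as a 2-methylpropene-1,3-diyl bis-nucleophile: closed chair allylboration at −78 °C delivers its silyl-bearing γ-carbon to the C10 aldehyde (C9–C10), and the methallylsilane so formed (10) attacks the BF3-activated C6 aldehyde through C7 in an anti SE2′ Hosomi–Sakurai closure (C6–C7), loss of Me3SiF placing the alkene regiospecifically at C8=C9. The closest known reactions are double allylboration of two separate aldehydes with γ-boryl allylboranes and γ-silylallylboration followed by Lewis acid allylsilane addition; their tandem use on one 1,4-dialdehyde to close a carbocycle is new. Ring B closes in a 7-endo mode with respect to the allyl unit (exo with respect to the carbonyl), the cis-1,2 placement of the formyl groups on ring A holding the termini within reach. C10 is set by reagent control (si-face attack dictated by the isopinocampheyl groups); C6 is set by the closing geometry, in which C7 must stay gauche to C1 and anti to C4, so the BF3-bound oxygen sits beside C5–H and not in the cleft between the fully substituted C1 and C4, giving the 6β-alcohol, while the transient C9 stereocentre is erased. The step needs the borane to react first at C10: the C6 formyl is the middle member of an all-cis C10/C6/C4–OSiEt3 array flanked by two fully substituted carbons and its intrinsic facial preference should be mismatched with the borane, whereas the C10 formyl has an open flank at C2–H. The tertiary cation at C8 disfavours the competing silyl-shift [3+2] annulation, and the bulky borinate on the C10 oxygen should slow Peterson elimination and oxygen-bridged closure.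

Step 8
Reactants: 11 cycloheptene diol
Product: 12 8α,9α-epoxy-2β-TBSO-4α-TESO-daucane-6β,10α-diol
Conditions: VO(acac)2 (5 mol %), t-BuOOH, CH2Cl2, 0 °C → rt
Reagents that add atoms: tert-butyl hydroperoxide, CC(C)(C)OO
Why: Hydroxyl-directed epoxidation should deliver oxygen syn to the allylic C10 hydroxyl to give the 8α,9α-epoxide, the homoallylic C6 hydroxyl directing far more slowly.

Step 9
Reactants: 12 epoxy diol
Product: 13 6β,10α-bis(angeloyloxy)-8α,9α-epoxy-2β-TBSO-4α-TESO-daucane
Conditions: angelic acid, 2,4,6-Cl3C6H2COCl, Et3N, toluene, rt; then 12, 80 °C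
Reagents that add atoms: angelic acid [(Z)-2-methylbut-2-enoic acid], C/C=C(/C)C(=O)O
Why: Yamaguchi-type esterification through the mixed 2,4,6-trichlorobenzoic anhydride without DMAP should acylate both secondary alcohols with retention and without Z-to-E isomerisation of the angelate, the silyl ethers staying inert.

Step 10
Reactants: 13 bis-angelate
Product: 14 target, 6β,10α-bis(angeloyloxy)-8α,9α-epoxydaucane-2β,4α-diol (CNP0265715.3)
Conditions: HF·pyridine, pyridine, THF, 0 °C → rt
Reagents that add atoms: none
Why: Pyridine-buffered fluoride cleavage of the tertiary triethylsilyl and secondary tert-butyldimethylsilyl ethers (silyl ether deprotection) should free the C4 and C2 hydroxyls without opening the epoxide or moving the esters.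

Compound list
1 | (S)-4-(tert-butyldimethylsilyloxy)cyclopent-2-en-1-one | C1=CC(=O)C[C@@H]1O[Si](C)(C)C(C)(C)C | starting material
2 | (3S,4S)-4-(tert-butyldimethylsilyloxy)-3-methyl-1-(trimethylsilyloxy)cyclopent-1-ene (methyl trans to OTBS) | C[C@H]1C=C(O[Si](C)(C)C)C[C@@H]1O[Si](C)(C)C(C)(C)C | intermediate
3 | (S)-4-(tert-butyldimethylsilyloxy)-3-methylcyclopent-2-en-1-one | CC1=CC(=O)C[C@@H]1O[Si](C)(C)C(C)(C)C | intermediate
4 | cis-fused 4-(tert-butyldimethylsilyloxy)-5-methylbicyclo[3.2.0]hept-6-en-2-one, OTBS anti to the cyclobutene | C1=C[C@@]2(C)[C@@H]1C(=O)C[C@@H]2O[Si](C)(C)C(C)(C)C | intermediate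
5 | 4-(tert-butyldimethylsilyloxy)-2-isopropyl-5-methylbicyclo[3.2.0]hept-6-en-2-ol, OH syn to the cyclobutene | C1=C[C@@]2(C)[C@@H]1[C@](O)(C(C)C)C[C@@H]2O[Si](C)(C)C(C)(C)C | intermediate
6 | triethylsilyl ether of 5 | C1=C[C@@]2(C)[C@@H]1[C@](O[Si](CC)(CC)CC)(C(C)C)C[C@@H]2O[Si](C)(C)C(C)(C)C | intermediate
7 | cis-dialdehyde (C6 and C10 formyl groups α on ring A; 2β-OTBS, 4α-OTES, 4β-isopropyl, 1β-methyl) | O=C[C@@]1(C)[C@@H](C=O)[C@](O[Si](CC)(CC)CC)(C(C)C)C[C@@H]1O[Si](C)(C)C(C)(C)C | intermediate
8 | trimethyl(2-methylallyl)silane | C=C(C)C[Si](C)(C)C | starting material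
9 | [(E)-2-methyl-3-(trimethylsilyl)allyl]diisopinocampheylborane (isopinocampheyl groups from (+)-α-pinene) | C[Si](C)(C)/C=C(\C)CB([C@@H]1C[C@@H]2C[C@H]([C@H]1C)C2(C)C)[C@@H]1C[C@@H]2C[C@H]([C@H]1C)C2(C)C | intermediate (not isolated)
10 | C10 diisopinocampheylborinate of the anti β-hydroxy allylsilane, C6 formyl group still free | C=C(C)[C@H]([Si](C)(C)C)[C@H](OB([C@@H]1C[C@@H]2C[C@H]([C@H]1C)C2(C)C)[C@@H]1C[C@@H]2C[C@H]([C@H]1C)C2(C)C)[C@@]3(C)[C@@H](C=O)[C@](O[Si](CC)(CC)CC)(C(C)C)C[C@@H]3O[Si](C)(C)C(C)(C)C | intermediate (not isolated)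
11 | 2β-TBSO-4α-TESO-daucan-8-ene-6β,10α-diol (cis-fused, 5β-H) | O[C@H]1CC(C)=C[C@H](O)[C@@]2(C)[C@@H]1[C@](O[Si](CC)(CC)CC)(C(C)C)C[C@@H]2O[Si](C)(C)C(C)(C)C | intermediate
12 | 8α,9α-epoxy-2β-TBSO-4α-TESO-daucane-6β,10α-diol | O[C@H]1C[C@]2(C)O[C@@H]2[C@H](O)[C@@]2(C)[C@@H]1[C@](O[Si](CC)(CC)CC)(C(C)C)C[C@@H]2O[Si](C)(C)C(C)(C)C | intermediate
13 | 6β,10α-bis(angeloyloxy)-8α,9α-epoxy-2β-TBSO-4α-TESO-daucane | C/C=C(/C)C(=O)O[C@H]1C[C@]2(C)O[C@@H]2[C@H](OC(=O)/C(C)=C\C)[C@@]2(C)[C@@H]1[C@](O[Si](CC)(CC)CC)(C(C)C)C[C@@H]2O[Si](C)(C)C(C)(C)C | intermediate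
14 | 6β,10α-bis(angeloyloxy)-8α,9α-epoxydaucane-2β,4α-diol (CNP0265715.3) | C/C=C(/C)C(=O)O[C@H]1C[C@]2(C)O[C@@H]2[C@H](OC(=O)/C(C)=C\C)[C@@]2(C)[C@@H]1[C@](O)(C(C)C)C[C@@H]2O | target

Total step count: 10. Longest linear sequence: 10 steps (1 → 14); 8 is a commercial reagent-fragment.

Steps most likely to fail

Step 7 (Proposed new method). The borane may add first to the C6 formyl group, which would leave the alkene at C7=C8. The β-boryloxy silane may also collapse by Peterson elimination, or the C10 oxygen may add to the activated C6 aldehyde so that the allylsilane closes an oxygen-bridged ether instead of the carbocycle. The fallback uses known chemistry (ring-closing metathesis), sets out from 5 and returns at 14. Ozonolysis of 5 (O3, pyridine, CH2Cl2, −78 °C) with the tertiary hydroxyl free should give lactol aldehyde F1, in which the C4 hydroxyl masks the C10 formyl group. 2-Methylallylboronic acid pinacol ester then adds to the only free aldehyde (C6) to give homoallylic alcohol F2. Excess vinylmagnesium bromide opens the lactol and adds at C10 to give triol F3. Second-generation Grubbs catalyst closes C8=C9 to give cycloheptene triol F4. VO(acac)2/t-BuOOH gives epoxy triol F5, Yamaguchi bis-angeloylation gives diester F6, and HF·pyridine removes the TBS group to reach 14. The C6 and C10 carbinol configurations rest on substrate control here and would be corrected at F4 by oxidation and reduction if needed.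

Step 3. Over-irradiation may trigger a photochemical 1,3-acyl shift of the β,γ-unsaturated ketone product, and facial discrimination by the silyloxy group may be incomplete with the small acetylene. The fallback sets out from 3 and returns at 5. Photocycloaddition of 3 with (Z)-1,2-dichloroethene, a photostable acetylene surrogate, gives dichlorocyclobutane ketone F7. Isopropyl Grignard addition (LaCl3·2LiCl) gives tertiary alcohol F8. Reductive dechlorination with sodium naphthalenide (THF, −78 °C) unveils the cyclobutene 5.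

Step 9. Acylation of the neopentyl, epoxide-flanked C10 hydroxyl may stall, and forcing it may isomerise the angelate to the tiglate. The fallback sets out from 12 and returns at 13. Both hydroxyls are acylated with 2-[bis(2,2,2-trifluoroethoxy)phosphoryl]propanoic acid (carbodiimide, DMAP, no alkene yet to isomerise) to give bis-phosphonate F9. A Z-selective Still–Gennari olefination with acetaldehyde (KHMDS, 18-crown-6, THF, −78 °C) then builds both angelate double bonds.

Further compounds
F1 | step 7 | lactol aldehyde (C4–O closed onto C10; C6 formyl free; anomeric mixture) | OC1O[C@@]2(C(C)C)C[C@H](O[Si](C)(C)C(C)(C)C)[C@]1(C)[C@H]2C=O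
F2 | step 7 | C6 methallyl carbinol of the lactol | OC1O[C@@]2(C(C)C)C[C@H](O[Si](C)(C)C(C)(C)C)[C@]1(C)[C@H]2[C@@H](O)CC(C)=C
F3 | step 7 | acyclic triol (C10 vinyl carbinol, C6 methallyl carbinol, C4–OH) | C=C[C@H](O)[C@@]1(C)[C@@H]([C@@H](O)CC(C)=C)[C@](O)(C(C)C)C[C@@H]1O[Si](C)(C)C(C)(C)C
F4 | step 7 | 2β-TBSO-daucan-8-ene-4α,6β,10α-triol | O[C@H]1CC(C)=C[C@H](O)[C@@]2(C)[C@@H]1[C@](O)(C(C)C)C[C@@H]2O[Si](C)(C)C(C)(C)C
F5 | step 7 | 8α,9α-epoxy-2β-TBSO-daucane-4α,6β,10α-triol | O[C@H]1C[C@]2(C)O[C@@H]2[C@H](O)[C@@]2(C)[C@@H]1[C@](O)(C(C)C)C[C@@H]2O[Si](C)(C)C(C)(C)C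
F6 | step 7 | 6β,10α-bis(angeloyloxy)-8α,9α-epoxy-2β-TBSO-daucan-4α-ol | C/C=C(/C)C(=O)O[C@H]1C[C@]2(C)O[C@@H]2[C@H](OC(=O)/C(C)=C\C)[C@@]2(C)[C@@H]1[C@](O)(C(C)C)C[C@@H]2O[Si](C)(C)C(C)(C)C
F7 | step 3 | 6,7-dichloro-4-(tert-butyldimethylsilyloxy)-5-methylbicyclo[3.2.0]heptan-2-one (mixture of chloride epimers) | ClC1C(Cl)[C@@]2(C)[C@@H]1C(=O)C[C@@H]2O[Si](C)(C)C(C)(C)C
F8 | step 3 | 6,7-dichloro-4-(tert-butyldimethylsilyloxy)-2-isopropyl-5-methylbicyclo[3.2.0]heptan-2-ol (mixture of chloride epimers) | ClC1C(Cl)[C@@]2(C)[C@@H]1[C@](O)(C(C)C)C[C@@H]2O[Si](C)(C)C(C)(C)C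
F9 | step 9 | 6β,10α-bis{2-[bis(2,2,2-trifluoroethoxy)phosphoryl]propanoyloxy}-8α,9α-epoxy-2β-TBSO-4α-TESO-daucane (epimeric at the phosphonate carbons) | CC(C(=O)O[C@H]1C[C@]2(C)O[C@@H]2[C@H](OC(=O)C(C)P(=O)(OCC(F)(F)F)OCC(F)(F)F)[C@@]2(C)[C@@H]1[C@](O[Si](CC)(CC)CC)(C(C)C)C[C@@H]2O[Si](C)(C)C(C)(C)C)P(=O)(OCC(F)(F)F)OCC(F)(F)F
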